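**Early times.** At early times the south-east flask made product quickly: 11% by 5.00 h, and 35% by 30.0 h. I ranked what changed by how fast it changed.

| setting | south-east | flask |
|---|---|---|
| starting material | 0.50 M | 0.50 M |
| partner | 2 M | 2.00 M |
| free catalyst | 25 mM | 25 mM |
| remark | the very flask that is asked about, followed so far |  |
| time |  | 3.0 d |

south-east run (percent of the starting material charged)

| time / h | product / % |
|---|---|
| 5.00 | 11 |
| 8.00 | 15 |
| 15.0 | 24 |
| 30.0 | 35 |
| 60.0 | 37 |

(each reading ± 1.5 percentage points)

- green: at 3.0 d add free catalyst, 50.0% of the amount charged, then wait 40 h
- amber: at 3.0 d take out 90% of the product then present, then wait 40 h
- teal: change nothing and wait 40 h more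

- product taken out counts as made
- additions bring no volume worth counting

- product, in percent of the starting material first charged, at 3.0 d
- the option that brings most further product ("none" if no option brings more than 2 percentage points) (green / amber / teal / none)
- product present, with what was taken out counted in, in percent of the starting material first charged, after green
- product present, with what was taken out counted in, in percent of the starting material first charged, after amber

**Fastest rung.** The rate fell first. Between 30.0 h and 60.0 h the run gained 2 percentage points, close to the scatter of 1.5 points, so as a rough reading the rate had dropped by a factor of about 33.0.

**Slower rung.** The charges moved far less. Counting what the product consumed, a rate of first order in starting material and in partner falls by a factor of 1.75, which is much less than the drop. So a rate of that form did not account for the drop. I took the late rate to be of first order in a falling free catalyst, though these readings cannot separate that from an equilibrium.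

**Catalyst capacity.** On that view the flask counts catalyst. I defined the capacity N, a turnover number, as product made per catalyst charged before the catalyst is lost: N = 7.40. So I expected about 37% at 3.0 d, and the same after teal or amber. Green's added catalyst should bring 18 points, giving 55.0%.

**The result.** The forecast gave 37.5%, 37.5% after green and 56.5% after amber, chose amber, and said “I read it as equilibrium”. The flask gave 38.2% at 3.0 d, 49.3% after green and 39.2% after amber, so green was best, gaining 11 points against 0.97 points for amber and for teal.

    starting material + partner + free catalyst → product + free catalyst, rate k1*[starting material]*[partner]*[free catalyst]/(1 + ([starting material]/sat1)) (33.0 mM, k = 0.00220 L² mol⁻² s⁻¹)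
    partner → decomposed reagent (k = 2.50 × 10⁻⁶ s⁻¹)
    starting material + free catalyst → spent catalyst (k = 3.50 × 10⁻⁵ L mol⁻¹ s⁻¹)

**Why it stopped.** The flask gave 95.5% in a run without the path from starting material + free catalyst to spent catalyst and 99.1% in a run without the crowding by starting material in the rate law, against 38.2%, so these two together, each a part of the reason, held the flask down. Green's gain over 40 h, counted per catalyst added, was 4.44 product, less than N. In the neighbour with 0.10 M of free catalyst, N allows 0.740 M, more than the 0.50 M charged, which makes starting material the limiting reagent. That flask gave 92.9%, with starting material at 0%.

The numbers in the tables were computed with made-up constants, noise included.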